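**Retrosynthetic overview**

1. Feature: in each acyl chain C3' is bonded to C2' (the CH2 next to the ester carbonyl C1') and lies β to the aldehyde carbon of its own CH2CHO arm. C3' is therefore the β-carbon of an enal, and C2' is a malonate carbon already esterified to O–C3 and to O–CH2–C1 of the cyclopentane.
2. Key disconnection: both C2'–C3' bonds are cut, giving core bis(allyl malonate) 20 and two molecules of acetal-bearing dienal 6 (two-directional iminium Michael addition). Deallylation with decarboxylation and acid unmasking follow.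
3. 20 comes from diol 17 in two acylations with monoallyl malonate 18: carbodiimide esterification of the primary hydroxyl, then Mitsunobu esterification at C3 with inversion. 17 comes from (1S,4R)-cis-4-acetoxycyclopent-2-en-1-ol 7 by Pd(PPh3)4-catalysed allylic alkylation (C5), oxidation to the enone, vinyl conjugate addition with methylation (C1, C2) and hydride reduction.
4. 6 comes from crotonaldehyde by α-bromination, acetalisation and Heck coupling with acrolein.
5. Rings: none is formed. The cyclopentane is carried over from 7, and the 1,3-dioxane (step 6) is a protecting ring opened in step 15.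

Key step: step 13

Remark on the chemistry: ring atoms are C1 (CH2O-acyl), C2 (CH3), C3 (O-acyl), C4 (CH2) and C5 (diol-bearing); chain atoms are C1'–C6'. C2' in 21 and 22 is a mixture of epimers, written without configuration, and is removed in step 14. The sense of induction in step 13 is taken from the accepted steric model for enal iminium ions of diarylprolinol silyl ethers.

**Route**

Step 1
Reactants: 1 crotonaldehyde
Product: 3 (Z)-2-bromobut-2-enal, via 2,3-dibromobutanal 2 (not isolated)
Conditions: Br2, CH2Cl2, 0 °C; then Et3N, 0 °C → rt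
Reagents that add atoms: bromine, BrBr
Why: Bromine adds across the enal C=C and triethylamine then removes the acidic α-hydrogen with loss of the β-bromide (bromination–dehydrobromination), which should give the more stable Z isomer with CH3 trans to CHO, the geometry needed for C4'=C5'.

Step 2
Reactants: 3 (Z)-2-bromobut-2-enal
Product: 4 (Z)-2-bromo-1,1-dimethoxybut-2-ene
Conditions: HC(OMe)3, MeOH, NH4NO3 (cat.), rt
Reagents that add atoms: trimethyl orthoformate, COC(OC)OC
Why: Mildly acid-catalysed acetalisation with the orthoester as water scavenger masks the formyl group that becomes the C4' aldehyde, so that only the aldehyde made in step 3 can form an iminium ion in step 13.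

Step 3
Reactants: 4 (Z)-2-bromo-1,1-dimethoxybut-2-ene; 5 acrolein
Product: 6 (2E,4E)-4-(dimethoxymethyl)hexa-2,4-dienal
Conditions: Pd(OAc)2 (5 mol %), Bu4NCl, NaHCO3, DMF, 50 °C
Reagents that add atoms: none
Why: Mizoroki–Heck coupling under ligand-free phase-transfer conditions joins the alkenyl bromide to the β-carbon of acrolein with retention of the bromide's alkene geometry, and syn β-hydride elimination should give the new C2=C3 bond as the E isomer.

Step 4
Reactants: 7 (1S,4R)-cis-4-acetoxycyclopent-2-en-1-ol; 8 dimethyl malonate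
Product: 9 dimethyl 2-[(1R,4S)-4-hydroxycyclopent-2-en-1-yl]propanedioate
Conditions: NaH, Pd(PPh3)4 (3 mol %), THF, 0 → 50 °C
Reagents that add atoms: none
Why: Tsuji–Trost allylic alkylation, in which Pd(PPh3)4 ionises the allylic acetate with inversion and the malonate anion attacks the π-allyl complex anti to the metal at the terminus remote from the hydroxyl, so that C5 is set with net retention (1,4-cis) from the enantiopure starting material.

Step 5
Reactants: 9 dimethyl 2-[(1R,4S)-4-hydroxycyclopent-2-en-1-yl]propanedioate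
Product: 10 2-[(1R,4S)-4-hydroxycyclopent-2-en-1-yl]propane-1,3-diol
Conditions: LiAlH4, THF, 0 °C → rt
Reagents that add atoms: none
Why: Hydride reduction of both ester groups gives the 2-substituted propane-1,3-diol, removes the acidic malonate hydrogen before the organometallic step and leaves the allylic alcohol and C5 untouched.

Step 6
Reactants: 10 2-[(1R,4S)-4-hydroxycyclopent-2-en-1-yl]propane-1,3-diol
Product: 11 (1S,4R)-4-(2,2-dimethyl-1,3-dioxan-5-yl)cyclopent-2-en-1-ol
Conditions: Me2C(OMe)2, PPTS (cat.), CH2Cl2, rt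
Reagents that add atoms: 2,2-dimethoxypropane, COC(C)(C)OC
Why: Acid-catalysed transketalisation closes the six-membered 1,3-dioxane on the 1,3-diol in preference to any ketal that would involve the remote ring hydroxyl.

Step 7
Reactants: 11 (1S,4R)-4-(2,2-dimethyl-1,3-dioxan-5-yl)cyclopent-2-en-1-ol
Product: 12 (4R)-4-(2,2-dimethyl-1,3-dioxan-5-yl)cyclopent-2-en-1-one
Conditions: MnO2, CH2Cl2, rt
Reagents that add atoms: none
Why: Manganese dioxide oxidises the allylic alcohol selectively to the enone under neutral conditions, so the γ-stereocentre (C5) should not be epimerised.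

Step 8
Reactants: 12 (4R)-4-(2,2-dimethyl-1,3-dioxan-5-yl)cyclopent-2-en-1-one
Product: 14 (2R,3S,4R)-4-(2,2-dimethyl-1,3-dioxan-5-yl)-3-ethenyl-2-methylcyclopentan-1-one, via bromomagnesium enolate 13 (not isolated)
Conditions: CH2=CHMgBr, CuBr·SMe2 (10 mol %), THF, −78 → −40 °C; then MeI, HMPA, −40 → 0 °C
Reagents that add atoms: vinylmagnesium bromide, C=C[Mg]Br; iodomethane, CI
Why: CuBr·SMe2-catalysed conjugate addition of the vinyl Grignard reagent should occur anti to the bulky C5 substituent (sets C1) and the regiodefined enolate should be methylated anti to the new vinyl group (sets C2), the usual trans,trans outcome of conjugate addition with enolate alkylation on 4-substituted cyclopentenones; the vinyl group serves as the masked hydroxymethyl group.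

Step 9
Reactants: 14 (2R,3S,4R)-4-(2,2-dimethyl-1,3-dioxan-5-yl)-3-ethenyl-2-methylcyclopentan-1-one
Product: 15 (1S,2R,3S,4R)-4-(2,2-dimethyl-1,3-dioxan-5-yl)-3-ethenyl-2-methylcyclopentan-1-ol
Conditions: LiBH(s-Bu)3, THF, −78 °C
Reagents that add atoms: none
Why: The bulky hydride should attack the cyclopentanone from the face opposite to the adjacent methyl group, as is known for 2-alkylcyclopentanones and prostaglandin E-type ketones, so the hydroxyl comes out cis to the methyl group, which is the C3 epimer that the inverting esterification of step 12 requires.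

Step 10
Reactants: 15 (1S,2R,3S,4R)-4-(2,2-dimethyl-1,3-dioxan-5-yl)-3-ethenyl-2-methylcyclopentan-1-ol
Product: 17 (1S,2R,3S,4R)-4-(2,2-dimethyl-1,3-dioxan-5-yl)-3-(hydroxymethyl)-2-methylcyclopentan-1-ol, via aldehyde 16 (not isolated)
Conditions: O3, CH2Cl2/MeOH, −78 °C; then NaBH4, −78 °C → rt
Reagents that add atoms: ozone, [O-][O+]=O
Why: Ozonolysis cleaves the vinyl group to the C1 aldehyde, which borohydride reduces in the same flask to the hydroxymethyl group, and C1 already has its stable trans,trans arrangement and should not epimerise under the cold, non-basic conditions.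

Step 11
Reactants: 17 (1S,2R,3S,4R)-4-(2,2-dimethyl-1,3-dioxan-5-yl)-3-(hydroxymethyl)-2-methylcyclopentan-1-ol; 18 monoallyl malonate
Product: 19 [(1S,2R,3S,5R)-5-(2,2-dimethyl-1,3-dioxan-5-yl)-3-hydroxy-2-methylcyclopentyl]methyl prop-2-en-1-yl propanedioate
Conditions: DCC, DMAP (5 mol %), CH2Cl2, −20 → 0 °C
Reagents that add atoms: none
Why: Steglich esterification with about one equivalent of the half-ester should acylate the unhindered primary hydroxyl in preference to the secondary C3 hydroxyl, which is flanked by the cis C2 methyl group, and capping this oxygen first keeps it from displacing the activated C3 oxygen (bridged ether formation) in step 12.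

Step 12
Reactants: 19 [(1S,2R,3S,5R)-5-(2,2-dimethyl-1,3-dioxan-5-yl)-3-hydroxy-2-methylcyclopentyl]methyl prop-2-en-1-yl propanedioate; 18 monoallyl malonate
Product: 20 [(1S,2R,3R,5R)-5-(2,2-dimethyl-1,3-dioxan-5-yl)-2-methyl-3-{[3-oxo-3-(prop-2-en-1-yloxy)propanoyl]oxy}cyclopentyl]methyl prop-2-en-1-yl propanedioate
Conditions: PPh3, DIAD, THF, 0 °C → rt
Reagents that add atoms: none
Why: In the Mitsunobu esterification the carboxylate of the malonate half-ester displaces the phosphonium-activated C3 oxygen in an SN2 reaction with inversion, which turns the cis (3S) alcohol into the required trans (3R) ester, while the far less acidic malonate CH2 groups should not compete as nucleophiles.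

Step 13
Reactants: 20 core bis(allyl malonate); 6 (2E,4E)-4-(dimethoxymethyl)hexa-2,4-dienal
Product: 21 bis-Michael adduct: 20 in which each malonate carbon C2' bears a (3S,4E)-4-(dimethoxymethyl)-1-oxohex-4-en-3-yl group (free CH2CHO arms, C2' epimer mixture)
Conditions: (R)-2-{bis[3,5-bis(trifluoromethyl)phenyl](trimethylsilyloxy)methyl}pyrrolidine (20 mol %), 6 (3 equiv), EtOH, 0 °C → rt
Reagents that add atoms: none
Why: The secondary amine condenses with 6 to an (E)-s-trans iminium ion, the enol form of each core-bound malonate adds to its β-carbon (the later C3'), and hydrolysis of the resulting enamine frees the CH2CHO arm and returns the amine; this is the diarylprolinol silyl ether-catalysed Michael addition of malonates to enals. No ring is closed; two C2'–C3' bonds are formed, one on each arm. In the iminium ion of the (R)-catalyst the CAr2(OSiMe3) group covers the Si face of C3 of the dienal, so the malonate should add to the Re face, which is (S) at both C3' (priority C4' > C2' > CH2CHO). The two arms are far apart and far from the ring stereocentres, so each addition should answer to the catalyst alone. The step needs 1,4- and not 1,6-addition, which the trisubstituted, acetal-bearing γ,δ-alkene with its substituted terminus should secure, and it needs the C4=C5 geometry to survive, which the mild, acid-free conditions should allow by disfavouring trienamine formation. C2' forms as a mixture, which does not matter.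

Step 14
Reactants: 21 bis-Michael adduct
Product: 23 [(1S,2R,3R,5R)-5-(2,2-dimethyl-1,3-dioxan-5-yl)-3-{[(3S,4E)-4-(dimethoxymethyl)-3-(2-oxoethyl)hex-4-enoyl]oxy}-2-methylcyclopentyl]methyl (3S,4E)-4-(dimethoxymethyl)-3-(2-oxoethyl)hex-4-enoate, via bis(hydrogen malonate) 22 (not isolated)
Conditions: Pd(PPh3)4 (5 mol %), HCO2H/Et3N (1:1), THF, rt; then toluene, 80 °C
Reagents that add atoms: none
Why: Pd(PPh3)4 with formate as hydride donor cleaves both allyl esters (Tsuji–Trost deallylation) to the malonic half-acids, which lose CO2 on gentle heating and so erase the uncontrolled C2' centres, while C3', the acetals and the acetonide should be unaffected in the buffered, amine-nucleophile-free medium.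

Step 15
Reactants: 23 bis(dimethyl acetal) acetonide
Product: 24 target, [(1S,2R,3R,5R)-5-(1,3-dihydroxypropan-2-yl)-3-{[(3S,4E)-4-formyl-3-(2-oxoethyl)hex-4-enoyl]oxy}-2-methylcyclopentyl]methyl (3S,4E)-4-formyl-3-(2-oxoethyl)hex-4-enoate
Conditions: aq. HCl (0.5 M), THF, 0 °C → rt
Reagents that add atoms: water, O
Why: Dilute aqueous acid hydrolyses the two dimethyl acetals and the acetonide, which are far more labile than the four ester groups, and the E enal geometry set in step 1 is the more stable one and should be kept.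

**Compound list**

1 | crotonaldehyde, (E)-but-2-enal | C/C=C/C=O | starting material
2 | 2,3-dibromobutanal (racemic anti-adduct, not isolated) | CC(Br)C(Br)C=O | intermediate
3 | (Z)-2-bromobut-2-enal | C/C=C(\Br)C=O | intermediate
4 | (Z)-2-bromo-1,1-dimethoxybut-2-ene | C/C=C(\Br)C(OC)OC | intermediate
5 | acrolein, prop-2-enal | C=CC=O | starting material
6 | (2E,4E)-4-(dimethoxymethyl)hexa-2,4-dienal | O=C/C=C/C(C(OC)OC)=C\C | intermediate
7 | (1S,4R)-cis-4-acetoxycyclopent-2-en-1-ol | O[C@@H]1C=C[C@H](OC(C)=O)C1 | starting material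
8 | dimethyl malonate | COC(=O)CC(=O)OC | starting material
9 | dimethyl 2-[(1R,4S)-4-hydroxycyclopent-2-en-1-yl]propanedioate | O[C@@H]1C=C[C@H](C(C(=O)OC)C(=O)OC)C1 | intermediate
10 | 2-[(1R,4S)-4-hydroxycyclopent-2-en-1-yl]propane-1,3-diol | O[C@@H]1C=C[C@H](C(CO)CO)C1 | intermediate
11 | (1S,4R)-4-(2,2-dimethyl-1,3-dioxan-5-yl)cyclopent-2-en-1-ol | O[C@@H]1C=C[C@H](C2COC(C)(C)OC2)C1 | intermediate
12 | (4R)-4-(2,2-dimethyl-1,3-dioxan-5-yl)cyclopent-2-en-1-one | O=C1C=C[C@H](C2COC(C)(C)OC2)C1 | intermediate
13 | bromomagnesium enolate of the 3-ethenyl ketone (3,4-trans, not isolated) | C=C[C@@H]1C=C(O[Mg]Br)C[C@H]1C2COC(C)(C)OC2 | intermediate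
14 | (2R,3S,4R)-4-(2,2-dimethyl-1,3-dioxan-5-yl)-3-ethenyl-2-methylcyclopentan-1-one | C=C[C@@H]1[C@@H](C)C(=O)C[C@H]1C2COC(C)(C)OC2 | intermediate
15 | (1S,2R,3S,4R)-4-(2,2-dimethyl-1,3-dioxan-5-yl)-3-ethenyl-2-methylcyclopentan-1-ol | C=C[C@@H]1[C@@H](C)[C@@H](O)C[C@H]1C2COC(C)(C)OC2 | intermediate
16 | (1S,2R,3S,5S)-5-(2,2-dimethyl-1,3-dioxan-5-yl)-3-hydroxy-2-methylcyclopentane-1-carbaldehyde (not isolated) | O=C[C@@H]1[C@@H](C)[C@@H](O)C[C@H]1C2COC(C)(C)OC2 | intermediate
17 | (1S,2R,3S,4R)-4-(2,2-dimethyl-1,3-dioxan-5-yl)-3-(hydroxymethyl)-2-methylcyclopentan-1-ol | OC[C@@H]1[C@@H](C)[C@@H](O)C[C@H]1C2COC(C)(C)OC2 | intermediate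
18 | monoallyl malonate, 3-oxo-3-(prop-2-en-1-yloxy)propanoic acid | OC(=O)CC(=O)OCC=C | starting material
19 | [(1S,2R,3S,5R)-5-(2,2-dimethyl-1,3-dioxan-5-yl)-3-hydroxy-2-methylcyclopentyl]methyl prop-2-en-1-yl propanedioate | C=CCOC(=O)CC(=O)OC[C@@H]1[C@@H](C)[C@@H](O)C[C@H]1C2COC(C)(C)OC2 | intermediate
20 | [(1S,2R,3R,5R)-5-(2,2-dimethyl-1,3-dioxan-5-yl)-2-methyl-3-{[3-oxo-3-(prop-2-en-1-yloxy)propanoyl]oxy}cyclopentyl]methyl prop-2-en-1-yl propanedioate | C=CCOC(=O)CC(=O)OC[C@@H]1[C@@H](C)[C@H](OC(=O)CC(=O)OCC=C)C[C@H]1C2COC(C)(C)OC2 | intermediate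
21 | bis-Michael adduct of 20 with two molecules of 6 (both C3' S, C2' unassigned) | C/C=C(/C(OC)OC)[C@@H](CC=O)C(C(=O)OCC=C)C(=O)OC[C@@H]1[C@@H](C)[C@H](OC(=O)C(C(=O)OCC=C)[C@H](CC=O)/C(C(OC)OC)=C\C)C[C@H]1C2COC(C)(C)OC2 | intermediate
22 | bis(hydrogen malonate) from 21 (both allyl esters cleaved, not isolated) | C/C=C(/C(OC)OC)[C@@H](CC=O)C(C(=O)O)C(=O)OC[C@@H]1[C@@H](C)[C@H](OC(=O)C(C(=O)O)[C@H](CC=O)/C(C(OC)OC)=C\C)C[C@H]1C2COC(C)(C)OC2 | intermediate
23 | [(1S,2R,3R,5R)-5-(2,2-dimethyl-1,3-dioxan-5-yl)-3-{[(3S,4E)-4-(dimethoxymethyl)-3-(2-oxoethyl)hex-4-enoyl]oxy}-2-methylcyclopentyl]methyl (3S,4E)-4-(dimethoxymethyl)-3-(2-oxoethyl)hex-4-enoate | C/C=C(/C(OC)OC)[C@@H](CC=O)CC(=O)OC[C@@H]1[C@@H](C)[C@H](OC(=O)C[C@H](CC=O)/C(C(OC)OC)=C\C)C[C@H]1C2COC(C)(C)OC2 | intermediate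
24 | [(1S,2R,3R,5R)-5-(1,3-dihydroxypropan-2-yl)-3-{[(3S,4E)-4-formyl-3-(2-oxoethyl)hex-4-enoyl]oxy}-2-methylcyclopentyl]methyl (3S,4E)-4-formyl-3-(2-oxoethyl)hex-4-enoate | C/C=C(/C=O)[C@@H](CC=O)CC(=O)OC[C@@H]1[C@@H](C)[C@H](OC(=O)C[C@H](CC=O)/C(C=O)=C\C)C[C@H]1C(CO)CO | target

**Step count**

Total: 15 steps. Longest linear sequence: 12 steps (7 → 24, steps 4–15); the dienal branch (steps 1–3) joins at step 13.

**Steps most likely to fail**

1. Step 13 (key step). The malonate may add 1,6 instead of 1,4. The dienal may be consumed through its trienamine, with self-condensation or loss of the C4=C5 geometry. The second addition may stall at the mono-adduct, or the face selectivity may be incomplete, giving C3' diastereomers that are hard to separate on the core. Fallback, setting out from 6 and returning at 23: the C3' centre is made on a simple malonate and the finished chain is attached afterwards. Diallyl malonate (C=CCOC(=O)CC(=O)OCC=C, in excess) is added to 6 with the same (R)-catalyst to give diallyl 2-[(3S,4E)-4-(dimethoxymethyl)-1-oxohex-4-en-3-yl]propanedioate F1, which can be purified and its enantiomeric purity checked. Pd(PPh3)4 with HCO2H/Et3N removes both allyl groups to give 2-[(3S,4E)-4-(dimethoxymethyl)-1-oxohex-4-en-3-yl]propanedioic acid F2, which on warming loses CO2 to give (3S,4E)-4-(dimethoxymethyl)-3-(2-oxoethyl)hex-4-enoic acid F3. Diol 17 is acylated at its primary hydroxyl with F3 (DCC, DMAP cat., CH2Cl2, −20 °C) to give [(1S,2R,3S,5R)-5-(2,2-dimethyl-1,3-dioxan-5-yl)-3-hydroxy-2-methylcyclopentyl]methyl (3S,4E)-4-(dimethoxymethyl)-3-(2-oxoethyl)hex-4-enoate F4. Mitsunobu esterification of F4 with a second portion of F3 (PPh3, DIAD), with inversion at C3, then gives 23.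

2. Step 12. At the hindered C3 alcohol the activated oxygen may be lost by elimination to the cyclopentene, or the ester may form with retention through an acyloxyphosphonium pathway. Fallback, setting out from 17 and returning at 20: inversion by sulfonate displacement, separated from the acylation. MsCl/Et3N converts 17 into [(1S,2R,3S,5R)-5-(2,2-dimethyl-1,3-dioxan-5-yl)-3-(methanesulfonyloxy)-2-methylcyclopentyl]methyl methanesulfonate F5. CsOAc with 18-crown-6 in toluene at 80 °C displaces both sulfonates, with SN2 inversion at C3, to give [(1S,2R,3R,5R)-3-acetoxy-5-(2,2-dimethyl-1,3-dioxan-5-yl)-2-methylcyclopentyl]methyl acetate F6. K2CO3 in MeOH frees the trans diol [(1S,2R,3R,5R)-5-(2,2-dimethyl-1,3-dioxan-5-yl)-3-hydroxy-2-methylcyclopentyl]methanol F7, and both of its hydroxyls are acylated with 18 (DCC, DMAP, CH2Cl2) to give 20.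

3. Step 3. Acrolein may polymerise under the basic, warm conditions, oxidative addition of the hindered alkenyl bromide may be slow, and metal hydride intermediates may scramble the alkene geometry. Fallback, setting out from 4 and returning at 6: Stille coupling of 4 with (E)-3-(tributylstannyl)prop-2-en-1-ol (Pd(PPh3)4, CuI, DMF) gives (2E,4E)-4-(dimethoxymethyl)hexa-2,4-dien-1-ol F8 with retention of both alkene geometries, and MnO2 in CH2Cl2 oxidises the allylic alcohol to 6.

**Further compounds**

F1 | step 13 | diallyl 2-[(3S,4E)-4-(dimethoxymethyl)-1-oxohex-4-en-3-yl]propanedioate | C/C=C(/C(OC)OC)[C@@H](CC=O)C(C(=O)OCC=C)C(=O)OCC=C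
F2 | step 13 | 2-[(3S,4E)-4-(dimethoxymethyl)-1-oxohex-4-en-3-yl]propanedioic acid | C/C=C(/C(OC)OC)[C@@H](CC=O)C(C(=O)O)C(=O)O
F3 | step 13 | (3S,4E)-4-(dimethoxymethyl)-3-(2-oxoethyl)hex-4-enoic acid | C/C=C(/C(OC)OC)[C@@H](CC=O)CC(=O)O
F4 | step 13 | [(1S,2R,3S,5R)-5-(2,2-dimethyl-1,3-dioxan-5-yl)-3-hydroxy-2-methylcyclopentyl]methyl (3S,4E)-4-(dimethoxymethyl)-3-(2-oxoethyl)hex-4-enoate | C/C=C(/C(OC)OC)[C@@H](CC=O)CC(=O)OC[C@@H]1[C@@H](C)[C@@H](O)C[C@H]1C2COC(C)(C)OC2
F5 | step 12 | [(1S,2R,3S,5R)-5-(2,2-dimethyl-1,3-dioxan-5-yl)-3-(methanesulfonyloxy)-2-methylcyclopentyl]methyl methanesulfonate | CS(=O)(=O)OC[C@@H]1[C@@H](C)[C@@H](OS(C)(=O)=O)C[C@H]1C2COC(C)(C)OC2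
F6 | step 12 | [(1S,2R,3R,5R)-3-acetoxy-5-(2,2-dimethyl-1,3-dioxan-5-yl)-2-methylcyclopentyl]methyl acetate | CC(=O)OC[C@@H]1[C@@H](C)[C@H](OC(C)=O)C[C@H]1C2COC(C)(C)OC2
F7 | step 12 | [(1S,2R,3R,5R)-5-(2,2-dimethyl-1,3-dioxan-5-yl)-3-hydroxy-2-methylcyclopentyl]methanol | OC[C@@H]1[C@@H](C)[C@H](O)C[C@H]1C2COC(C)(C)OC2
F8 | step 3 | (2E,4E)-4-(dimethoxymethyl)hexa-2,4-dien-1-ol | OC/C=C/C(C(OC)OC)=C\C
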